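## The problem

Compound 23 is a cyclohexene carrying two 7-methoxycoumarin units. Ring numbering used throughout: C1 is the quaternary carbon (methyl, and the (E)-ethenyl arm whose first carbon is Cα and which ends in coumarin A); C2 and C3 are methylenes; C4 is the methyl-bearing alkene carbon; C5 is the alkene CH; C6 is the CH bonded directly to C6 of coumarin B.

- The two stereocentres are adjacent, (1R,6S), with the C1 methyl cis to coumarin B. C6 is the easier one to set, and once set its aryl group can decide the face on which the crowded quaternary C1 is completed.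
- The trisubstituted alkene must sit at C4=C5 only. C6–H is allylic and benzylic, so acid, strong base or metal hydrides can move the double bond to C5=C6, into conjugation with coumarin B, and erase the C6 stereocentre.
- Both coumarins are aryl-ester lactones and Michael acceptors. They will not survive organolithium or Grignard reagents near room temperature, hot alkoxide or hydroxide, hydrazine, aluminium hydrides or unselective hydrogenation, and the styryl double bond must stay E.
- C2 lies next to the quaternary carbon that bears the styryl group, so a long-lived radical or cation at C2 invites a 1,2-alkenyl shift.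
- The enabling feature is the adjacency of the aryl-bearing C6 and the alkenyl-bearing C1. With a carbonyl group on C2, C1 and C6 are the α- and β-carbons of a 2-methylcyclohex-2-enone, so both coumarins can be attached in one conjugate-addition/enolate-trapping operation. C4 can hold its methyl group as a temporary stereocentre that steers this operation and is later flattened into the alkene.

## Retrosynthesis

**23 ⇒ 21 ⇒ 20 (oxygen returned to C2).** No skeletal bond is cut; the C2 methylene is traced back to the sulfonyl hydrazone 21 and the ketone 20. Oxygen at C2, and at no other ring carbon, makes C1 and C6 an α/β pair. The precursor is no smaller, but it holds the one functional group from which both ring–coumarin bonds can be made. The forward step must turn C=O into CH2 at a neopentyl carbon without touching the lactones, the homoallylic C4=C5 bond or C6–H. Hydride reduction of the hydrazone is chosen over an alcohol/thiocarbonyl/stannane deoxygenation, because a free C2 radical sits β to the styryl double bond and would close onto it (benzylic cyclopropylcarbinyl radical, then 1,2-shift).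

**20 ⇒ 18 ⇒ 16 (the alkene traced back to a saturated ketone).** Again no bond is cut. The C4=C5 alkene of 20 comes from the conjugated C3=C4 enone 18 by deconjugation, and 18 comes from the saturated ketone 16 by dehydrogenation. Because C1 is quaternary, 16 can enolise only towards C3, so the dehydrogenation is regiospecific; because the α′ position is blocked, the dienolate of 18 can only be extended through C5, and kinetic α-protonation then places the double bond at C4=C5. Elimination-based ways of making this alkene would give C3=C4/C4=C5 mixtures. Going back to 16 adds a stereocentre at C4, which is what makes the next disconnection stereocontrolled. The forward steps must avoid the exocyclic diene and re-conjugation.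

**16 ⇒ 6 + 14 + 12 (key disconnection).** The bonds C6–C(aryl) and C1–Cα are cut together. Cutting only C1–Cα would require regioselective enolate formation between two α-carbons of a 3-aryl ketone. Cutting only C6–aryl would require a cross-conjugated 2-alkenyl enone prone to 1,6-addition. Cutting both uses the enolate born in the conjugate addition exactly where it is formed. The precursors are the small enone 6 (one stereocentre), the arylzinc chloride 14 and the (E)-bromoalkene 12. The forward reaction must add the aryl group trans to the C4 methyl, alkenylate the fully substituted enolate carbon trans to the new aryl group, and leave both lactones alone.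

**6 ⇒ 5 ⇒ 4 ⇒ 2 ⇒ 1 (the enone).** The C2–CH3 bond and the C2=C3 unsaturation are removed. Direct deprotonation of 1 distinguishes its two α-methylenes poorly, so the site is fixed by formylation (2), which under equilibrating conditions goes to the methylene remote from the ring methyl. C-Methylation with deformylation gives 4, and chlorination at the more substituted α-carbon (5) with loss of HCl gives 6. The stereocentre of 1 is never enolisable on this path.

**14 and 12 ⇒ 10 ⇒ 8 ⇒ 7 (the coumarins).** Both coupling partners come from one aryl iodide, 10: the C–Zn bond of 14 by halogen–metal exchange and transmetalation, and the bromoethenyl group of 12 by Heck coupling to the acrylic acid 11 followed by bromodecarboxylation. The pyranone ring of 10 is cut at C3=C4 and the lactone C–O bond, back to the salicylaldehyde 8 and then to commercial 7. Iodine is introduced before the lactone ring because halogenation of a finished 7-methoxycoumarin would compete at C3 and C8.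

## Roads not taken

**Alternative 1:** Vinylsilane-terminated cyclisation onto a benzylic cation.
- Cut: the ring bond C5–C6.
- Forward key step: a Lewis acid ionises the benzylic carbinol A2 (either epimer). The cation is stabilised by the ortho methoxy group of coumarin B. The silicon-bearing carbon of the (Z)-vinylsilane attacks in a 6-endo closure and silicon is lost, giving the silyl-protected hydroxymethyl cyclohexene A1.
- Merits: the alkene is placed at C4=C5 by silicon with no ambiguity, C2 and C3 arrive as methylenes, and no oxygen has to be removed at C2. On this point it is better than the chosen plan, whose weakest stage is the late carbonyl removal.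
- Weak points: the quaternary C1 must be made enantioselectively in an open chain. It must then control C6 in a cation cyclisation in which its two competing substituents (methyl and silyloxymethyl) differ little in size. The electron-rich benzylic cation can also eliminate. The styryl arm must still be grown from the hydroxymethyl group by deprotection, oxidation to a neopentyl aldehyde and an olefination of uncertain E/Z ratio with a coumarin-bearing ylide.
- Comparison: the chosen plan sets against it convergence (both coumarins and the E alkene arrive in one operation) and two facial selections with strong ring-based bias.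

**Alternative 2:** Three-component conjunctive coupling across a dienyl boronate.
- Cut: C1–C2 and C6–aryl in an open-chain precursor.
- Forward key step: the organolithium A6 adds to boron of the (Z)-dienyl pinacol boronate A4. An arylpalladium species from the aryl triflate A5 then induces 1,2-migration of the alkyl group from boron to C1 while the aryl group bonds to C6, giving the tertiary boronate A3. Ring-closing metathesis of its two terminal alkenes would fix C4=C5, and the boron would be exchanged for the alkenyl arm.
- Merits: both stereocentres are set in one catalyst-controlled event, without chiral-pool material and without a relay centre to erase; the alkene position is fixed by metathesis and there is no oxygen to remove. In how the stereochemistry originates it is better than the chosen plan.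
- Weak points: coumarin B is present only as a 2-methoxy-4-silyloxyphenyl ring, so its pyranone must be built late (desilylation, ortho-formylation, olefination/lactonisation). The alkenyl arm must be installed on a hindered tertiary boronate with alkenyl-metal reagents that coumarin A cannot survive. The α-methyl, β-vinyl alkenyl boronate is a demanding substrate with a competing π-allyl pathway.
- Comparison: the chosen plan sets against it the intact delivery of both coumarins and far fewer steps spent on aromatic construction.

**Alternative 3:** Geometry-transferring Diels–Alder reaction of an α-methyl enal, then silicon shift.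
- Cut: C1–C2 and C5–C6 in a [4+2] sense.
- Forward key step: the (E)-enal A8 (C6=C1 as dienophile) and the silyl diene A9 combine under a cationic chiral oxazaborolidine Lewis acid to give the aldehyde A7. The E geometry of A8 puts the aryl group trans to the formyl group, hence cis to the C1 methyl as required. Protodesilylation of the allylsilane then moves the double bond from C3=C4 to C4=C5, and the formyl group is olefinated to the styryl arm.
- Merits: the ring and both stereocentres form in one step, the alkene is placed by silicon, and nothing has to be deoxygenated. On step count and on the endgame this road is better than the chosen one and would merit parallel exploration.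
- Weak points: a β-aryl, α-methyl enal with an electron-rich aryl group is a poor dienophile. The lactone carbonyl competes for the Lewis acid. The regiochemistry relies on the 2-methyl group of A9 overriding its 1-silyl group. The neopentyl aldehyde must be converted into an E styrene with a base-sensitive coumarin ylide. Acidic protodesilylation could carry the alkene on into conjugation with coumarin B.
- Comparison: the chosen plan sets against it two stereo-defining events that each have close analogy in 5-substituted cyclohexenones, and an E alkene secured before the coupling.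

Key step: step 10

Remark on the chemistry: (S)-3-methylcyclohexan-1-one (1) is assumed to be purchasable in high enantiomeric purity; every absolute configuration derives from it. The Why lines use the ring numbering C1–C6 defined under "The problem"; compound names use their own locants.

## Route

Step 1
Reactants: 1 (S)-3-methylcyclohexan-1-one
Product: 2 (5S)-2-(hydroxymethylidene)-5-methylcyclohexan-1-one
Conditions: HCO2Et, NaH, cat. EtOH, Et2O, 0 → 23 °C; aq. HCl work-up
Reagents that add atoms: ethyl formate, CCOC=O
Why: Crossed Claisen condensation (α-formylation) under equilibrating conditions should place the formyl group on the α-methylene remote from the ring methyl, which fixes the site of the later methylation; the stereocentre is not enolisable.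

Step 2
Reactants: 2 (5S)-2-(hydroxymethylidene)-5-methylcyclohexan-1-one
Product: 4 (5S)-2,5-dimethylcyclohexan-1-one (C2 epimers), via 2-formyl-2-methyl ketone 3 (not isolated)
Conditions: MeI, K2CO3, acetone, reflux; then 2 M NaOH (aq), 23 °C
Reagents that add atoms: iodomethane, CI
Why: C-Alkylation of the β-dicarbonyl enolate, then retro-Claisen deformylation of the non-enolisable β-keto aldehyde; the C2 configuration is irrelevant because C2 becomes sp2 in step 4.

Step 3
Reactants: 4 (5S)-2,5-dimethylcyclohexan-1-one
Product: 5 (5S)-2-chloro-2,5-dimethylcyclohexan-1-one (C2 epimers)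
Conditions: SO2Cl2, CH2Cl2, 0 → 23 °C
Reagents that add atoms: sulfuryl chloride, O=S(=O)(Cl)Cl
Why: α-Chlorination through the more substituted enol should put chlorine on the methyl-bearing α-carbon, the classical entry to 2-alkylcyclohex-2-enones.

Step 4
Reactants: 5 (5S)-2-chloro-2,5-dimethylcyclohexan-1-one
Product: 6 (5S)-2,5-dimethylcyclohex-2-en-1-one
Conditions: Li2CO3, LiBr, DMF, 120 °C
Reagents that add atoms: none
Why: Dehydrochlorination of the tertiary α-chloro ketone to the conjugated endocyclic enone; the methyl-bearing stereocentre is neither α nor γ to the carbonyl group and should keep its S configuration.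

Step 5
Reactants: 7 2-hydroxy-4-methoxybenzaldehyde
Product: 8 2-hydroxy-5-iodo-4-methoxybenzaldehyde
Conditions: ICl, AcOH, 23 °C
Reagents that add atoms: iodine monochloride, ClI
Why: Electrophilic aromatic iodination para to the phenol and ortho to the methoxy group; the other activated position lies between the two oxygens and is more hindered.

Step 6
Reactants: 8 2-hydroxy-5-iodo-4-methoxybenzaldehyde
Product: 10 6-iodo-7-methoxy-2H-chromen-2-one, via Z-cinnamate ester 9 (not isolated)
Conditions: Ph3P=CHCO2Et, PhNEt2, reflux
Reagents that add atoms: ethyl (triphenylphosphoranylidene)acetate, CCOC(=O)C=P(c1ccccc1)(c1ccccc1)c1ccccc1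
Why: Wittig olefination of the salicylaldehyde, thermal E/Z equilibration and lactonisation of the Z ester, the standard one-flask coumarin synthesis.

Step 7
Reactants: 10 6-iodo-7-methoxy-2H-chromen-2-one
Product: 11 (2E)-3-(7-methoxy-2-oxo-2H-chromen-6-yl)prop-2-enoic acid
Conditions: acrylic acid, Pd(OAc)2 (cat.), P(o-tol)3, Et3N, DMF, 90 °C; aq. HCl work-up
Reagents that add atoms: acrylic acid, C=CC(=O)O
Why: Heck reaction; syn insertion and syn β-hydride elimination give the E acid, and the coumarin C3=C4 bond is a far poorer acceptor than acrylic acid.

Step 8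
Reactants: 11 (2E)-3-(7-methoxy-2-oxo-2H-chromen-6-yl)prop-2-enoic acid
Product: 12 6-[(E)-2-bromoethenyl]-7-methoxy-2H-chromen-2-one
Conditions: NBS, LiOAc (cat.), MeCN–H2O, 23 °C
Reagents that add atoms: N-bromosuccinimide, O=C1CCC(=O)N1Br
Why: Hunsdiecker-type bromodecarboxylation of an electron-rich cinnamic acid; the benzylic cation formed on bromination is stabilised by the ortho methoxy group, and loss of CO2 should return the E bromoalkene.

Step 9
Reactants: 10 6-iodo-7-methoxy-2H-chromen-2-one
Product: 14 chloro(7-methoxy-2-oxo-2H-chromen-6-yl)zinc (used as its THF solution), via arylmagnesium chloride 13 (not isolated)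
Conditions: iPrMgCl·LiCl, THF, −40 °C; then ZnCl2 (THF), −40 → 0 °C
Reagents that add atoms: zinc chloride, Cl[Zn]Cl
Why: Iodine–magnesium exchange, accelerated by the ortho methoxy group and expected to outrun attack on the lactone at −40 °C, followed at once by transmetalation to the much less basic arylzinc chloride.

Step 10
Reactants: 6 (5S)-2,5-dimethylcyclohex-2-en-1-one; 14 chloro(7-methoxy-2-oxo-2H-chromen-6-yl)zinc; 12 6-[(E)-2-bromoethenyl]-7-methoxy-2H-chromen-2-one
Product: 16 (2R,3R,5S)-3-(7-methoxy-2-oxo-2H-chromen-6-yl)-2-[(E)-2-(7-methoxy-2-oxo-2H-chromen-6-yl)ethenyl]-2,5-dimethylcyclohexan-1-one, via trimethylsilyl enol ether 15 (not isolated)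
Conditions: [Rh(cod)Cl]2 (cat.), Me3SiCl, THF, 0 → 23 °C; then 12, Pd(OAc)2 (cat.), P(tBu)3·HBF4, CsF, THF–DMF, 60 °C
Reagents that add atoms: none
Why: Proposed new method: Transmetalation from zinc gives an aryl complex of monovalent rhodium that adds syn across C1=C6 of 6 with the aryl group on C6, and the resulting oxa-π-allyl rhodium enolate is silylated by Me3SiCl, which regenerates the rhodium chloride and fixes the enolate as the tetrasubstituted C1=C2 enol ether 15. CsF, together with the ZnCl2 already in the flask, then releases a zinc enolate that transmetalates to the (E)-alkenylpalladium bromide formed by oxidative addition of 12 to zerovalent palladium (from Pd(OAc)2 and the phosphine), and reductive elimination from the C-bound enolate of divalent palladium makes C1–Cα with retention of the E geometry. The closest known reaction types are the rhodium-catalysed 1,4-addition of arylzinc chlorides to enones with chlorosilane trapping and the palladium-catalysed, fluoride-promoted α-arylation and α-alkenylation of silyl enol ethers and ketone enolates to quaternary carbons; their fusion in one flask on an α-methyl enone is what is new. No ring is closed. C6 is set by the C4 methyl group: in the half-chair with that methyl pseudoequatorial the aryl–rhodium bond is delivered axially to the face anti to it, giving the 3,5-trans product. C1 is set by the new aryl group, which should sit pseudoaxial in 15 to avoid allylic strain with the C1 methyl and so shields one face; palladium and hence the alkenyl group enter anti to it, leaving the C1 methyl cis to coumarin B. The step needs chemoselectivity for the cyclohexenone over the coumarin Michael acceptors (the ring enone is the stronger acceptor and the 7-methoxy group deactivates the lactones), absence of free 14 in the palladium stage (6 is used in slight excess so that no Negishi coupling with 12 can occur), and reductive elimination faster than β-hydride loss from the palladium enolate (bulky, electron-rich P(tBu)3).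

Step 11
Reactants: 16 (2R,3R,5S)-3-(7-methoxy-2-oxo-2H-chromen-6-yl)-2-[(E)-2-(7-methoxy-2-oxo-2H-chromen-6-yl)ethenyl]-2,5-dimethylcyclohexan-1-one
Product: 18 (5R,6R)-5-(7-methoxy-2-oxo-2H-chromen-6-yl)-6-[(E)-2-(7-methoxy-2-oxo-2H-chromen-6-yl)ethenyl]-3,6-dimethylcyclohex-2-en-1-one, via trimethylsilyl enol ether 17 (not isolated)
Conditions: Me3SiOTf, Et3N, CH2Cl2, 0 °C; then Pd(OAc)2 (1.1 equiv), MeCN, 40 °C
Reagents that add atoms: none
Why: Saegusa–Ito dehydrogenation; only C3 carries α-hydrogens (C1 is quaternary), so soft enolisation is regiospecific, and syn β-hydride elimination from the C3 palladium enolate removes the C4 hydrogen and flattens the relay stereocentre into the C3=C4 enone.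

Step 12
Reactants: 18 (5R,6R)-5-(7-methoxy-2-oxo-2H-chromen-6-yl)-6-[(E)-2-(7-methoxy-2-oxo-2H-chromen-6-yl)ethenyl]-3,6-dimethylcyclohex-2-en-1-one
Product: 20 (5R,6R)-5-(7-methoxy-2-oxo-2H-chromen-6-yl)-6-[(E)-2-(7-methoxy-2-oxo-2H-chromen-6-yl)ethenyl]-3,6-dimethylcyclohex-3-en-1-one, via trimethylsilyl dienol ether 19 (not isolated)
Conditions: Me3SiOTf, Et3N, CH2Cl2, 0 → 23 °C; then Bu4NF, AcOH, THF, −78 °C
Reagents that add atoms: none
Why: With the α′ carbon (C1) quaternary, O-silylation and γ-deprotonation should give the endocyclic 2-silyloxy-1,3-diene (C2=C3, C4=C5); fluoride then releases the dienolate in the presence of acetic acid, and kinetic protonation at the α-carbon C3 is the classical deconjugation to a β,γ-unsaturated ketone.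

Step 13
Reactants: 20 (5R,6R)-5-(7-methoxy-2-oxo-2H-chromen-6-yl)-6-[(E)-2-(7-methoxy-2-oxo-2H-chromen-6-yl)ethenyl]-3,6-dimethylcyclohex-3-en-1-one
Product: 21 N'-{(5S,6R)-5-(7-methoxy-2-oxo-2H-chromen-6-yl)-6-[(E)-2-(7-methoxy-2-oxo-2H-chromen-6-yl)ethenyl]-3,6-dimethylcyclohex-3-en-1-ylidene}-4-methylbenzenesulfonohydrazide
Conditions: TsNHNH2, THF–MeOH, 4 Å molecular sieves, 40 °C
Reagents that add atoms: 4-methylbenzenesulfonohydrazide, Cc1ccc(cc1)S(=O)(=O)NN
Why: Hydrazone condensation without added acid, so that the β,γ-alkene is not drawn back into conjugation; the C=N geometry is of no consequence for step 14.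

Step 14
Reactants: 21 N'-{(5S,6R)-5-(7-methoxy-2-oxo-2H-chromen-6-yl)-6-[(E)-2-(7-methoxy-2-oxo-2H-chromen-6-yl)ethenyl]-3,6-dimethylcyclohex-3-en-1-ylidene}-4-methylbenzenesulfonohydrazide
Product: 23 7-methoxy-6-{(1S,6R)-6-[(E)-2-(7-methoxy-2-oxo-2H-chromen-6-yl)ethenyl]-3,6-dimethylcyclohex-2-en-1-yl}-2H-chromen-2-one, via N-boryl tosylhydrazine 22 (not isolated)
Conditions: catecholborane, CHCl3, 0 °C; then NaOAc·3H2O, 60 °C
Reagents that add atoms: none
Why: Caglioti-type tosylhydrazone reduction: hydride adds to C=N, acetate triggers loss of sulfinate and the diazene extrudes N2, leaving CH2 at C2 with the non-conjugated C4=C5 bond in place (only conjugated hydrazones transpose). It is preferred to a thiocarbonyl/stannane deoxygenation because a long-lived C2 radical next to the styryl-bearing quaternary carbon would invite a 1,2-alkenyl shift; no stereocentre is touched.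

## Compound list

1 | (S)-3-methylcyclohexan-1-one | O=C1CCC[C@H](C)C1 | starting material
2 | (5S)-2-(hydroxymethylidene)-5-methylcyclohexan-1-one (chelated enol form) | O=C1C[C@@H](C)CCC1=CO | intermediate
3 | (4S)-1,4-dimethyl-2-oxocyclohexane-1-carbaldehyde (C1 epimers) | CC1(C=O)CC[C@H](C)CC1=O | intermediate
4 | (5S)-2,5-dimethylcyclohexan-1-one (C2 epimers) | CC1CC[C@H](C)CC1=O | intermediate
5 | (5S)-2-chloro-2,5-dimethylcyclohexan-1-one (C2 epimers) | CC1(Cl)CC[C@H](C)CC1=O | intermediate
6 | (5S)-2,5-dimethylcyclohex-2-en-1-one | CC1=CC[C@H](C)CC1=O | intermediate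
7 | 2-hydroxy-4-methoxybenzaldehyde | COc1ccc(C=O)c(O)c1 | starting material
8 | 2-hydroxy-5-iodo-4-methoxybenzaldehyde | COc1cc(O)c(C=O)cc1I | intermediate
9 | ethyl (2Z)-3-(2-hydroxy-5-iodo-4-methoxyphenyl)prop-2-enoate (formed with its E isomer, which equilibrates) | CCOC(=O)/C=C\c1cc(I)c(OC)cc1O | intermediate
10 | 6-iodo-7-methoxy-2H-chromen-2-one | COc1cc2oc(=O)ccc2cc1I | intermediate
11 | (2E)-3-(7-methoxy-2-oxo-2H-chromen-6-yl)prop-2-enoic acid | COc1cc2oc(=O)ccc2cc1/C=C/C(=O)O | intermediate
12 | 6-[(E)-2-bromoethenyl]-7-methoxy-2H-chromen-2-one | COc1cc2oc(=O)ccc2cc1/C=C/Br | intermediate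
13 | chloro(7-methoxy-2-oxo-2H-chromen-6-yl)magnesium | COc1cc2oc(=O)ccc2cc1[Mg]Cl | intermediate
14 | chloro(7-methoxy-2-oxo-2H-chromen-6-yl)zinc | COc1cc2oc(=O)ccc2cc1[Zn]Cl | intermediate
15 | 6-[(1S,5S)-2,5-dimethyl-3-(trimethylsilyloxy)cyclohex-2-en-1-yl]-7-methoxy-2H-chromen-2-one (aryl trans to the C5 methyl) | CC1=C(O[Si](C)(C)C)C[C@@H](C)C[C@@H]1c1cc2ccc(=O)oc2cc1OC | intermediate
16 | (2R,3R,5S)-3-(7-methoxy-2-oxo-2H-chromen-6-yl)-2-[(E)-2-(7-methoxy-2-oxo-2H-chromen-6-yl)ethenyl]-2,5-dimethylcyclohexan-1-one | COc1cc2oc(=O)ccc2cc1/C=C/[C@@]1(C)C(=O)C[C@@H](C)C[C@@H]1c1cc2ccc(=O)oc2cc1OC | intermediate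
17 | trimethylsilyl enol ether of 16 (C1=C6 enol ether in the locants of 16; the three stereocentres as in 16) | COc1cc2oc(=O)ccc2cc1/C=C/[C@@]1(C)C(O[Si](C)(C)C)=C[C@@H](C)C[C@@H]1c1cc2ccc(=O)oc2cc1OC | intermediate
18 | (5R,6R)-5-(7-methoxy-2-oxo-2H-chromen-6-yl)-6-[(E)-2-(7-methoxy-2-oxo-2H-chromen-6-yl)ethenyl]-3,6-dimethylcyclohex-2-en-1-one | COc1cc2oc(=O)ccc2cc1/C=C/[C@@]1(C)C(=O)C=C(C)C[C@@H]1c1cc2ccc(=O)oc2cc1OC | intermediate
19 | trimethylsilyl dienol ether of 18 (1-trimethylsilyloxycyclohexa-1,3-diene, double bonds C1=C2 and C3=C4 in the locants of 18; C5 and C6 as in 18) | COc1cc2oc(=O)ccc2cc1/C=C/[C@@]1(C)C(O[Si](C)(C)C)=CC(C)=C[C@@H]1c1cc2ccc(=O)oc2cc1OC | intermediate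
20 | (5R,6R)-5-(7-methoxy-2-oxo-2H-chromen-6-yl)-6-[(E)-2-(7-methoxy-2-oxo-2H-chromen-6-yl)ethenyl]-3,6-dimethylcyclohex-3-en-1-one | COc1cc2oc(=O)ccc2cc1/C=C/[C@@]1(C)C(=O)CC(C)=C[C@@H]1c1cc2ccc(=O)oc2cc1OC | intermediate
21 | N'-{(5S,6R)-5-(7-methoxy-2-oxo-2H-chromen-6-yl)-6-[(E)-2-(7-methoxy-2-oxo-2H-chromen-6-yl)ethenyl]-3,6-dimethylcyclohex-3-en-1-ylidene}-4-methylbenzenesulfonohydrazide (C=N geometry as formed) | COc1cc2oc(=O)ccc2cc1/C=C/[C@@]1(C)C(=NNS(=O)(=O)c2ccc(C)cc2)CC(C)=C[C@@H]1c1cc2ccc(=O)oc2cc1OC | intermediate
22 | N-boryl tosylhydrazine from hydride addition to C=N of 21 (1,3,2-benzodioxaborol-2-yl on the ring-bound nitrogen; new CH–N centre as an epimer mixture) | COc1cc2oc(=O)ccc2cc1/C=C/[C@@]1(C)C(N(NS(=O)(=O)c2ccc(C)cc2)B2Oc3ccccc3O2)CC(C)=C[C@@H]1c1cc2ccc(=O)oc2cc1OC | intermediate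
23 | 7-methoxy-6-{(1S,6R)-6-[(E)-2-(7-methoxy-2-oxo-2H-chromen-6-yl)ethenyl]-3,6-dimethylcyclohex-2-en-1-yl}-2H-chromen-2-one | COc1cc2oc(=O)ccc2cc1/C=C/[C@@]1(C)CCC(C)=C[C@@H]1c1cc2ccc(=O)oc2cc1OC | target

## Step count and least certain steps

Total: 14 steps. Longest linear sequence: 9 steps (1 → 23 through steps 1–4 and 10–14; equally 7 → 23 through steps 5–8 and 10–14).

**Step 10 (key step, proposed new method).**
- What may go wrong: carbometalation of the α-methyl enone may be slow enough that aryl transfer to a coumarin C4 or protodezincation competes. In the second stage, the enolate at the fully substituted C1, flanked by the aryl-bearing C6, may be protonated or lose a β-hydride faster than it undergoes C–C reductive elimination. Any arylzinc left over would cross-couple with the bromoalkene.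
- Fallback (known chemistry), from 6 and 14 back to 16: the rhodium step is run alone and the silyl enol ether 15 is isolated. Mukaiyama aldol addition of acetaldehyde to 15 (TiCl4, CH2Cl2, −78 °C), anti to the aryl group, should give (2S,3R,5S)-2-(1-hydroxyethyl)-3-(7-methoxy-2-oxo-2H-chromen-6-yl)-2,5-dimethylcyclohexan-1-one F1. Syn dehydration with the Burgess reagent, possible only towards the methyl group, gives (2R,3R,5S)-2-ethenyl-3-(7-methoxy-2-oxo-2H-chromen-6-yl)-2,5-dimethylcyclohexan-1-one F2. A Heck reaction of F2 with the aryl iodide 10 (Pd(OAc)2, P(o-tol)3, Et3N, DMF) installs coumarin A with E geometry and returns to 16.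

**Step 14.**
- What may go wrong: loss of N2 from the alkyl diazene may acquire radical character, and a C2 radical can close onto the neighbouring styryl double bond, leading to 1,2-alkenyl shift or cyclopropane formation. Migration of the C4=C5 bond towards conjugation during steps 13–14 is the second hazard.
- Fallback, from 20 back to 23: thioketalisation with ethane-1,2-dithiol and BF3·OEt2 at low temperature gives the 1,3-dithiolane of 20, F3. Desulfurisation with Raney nickel (Ni), deactivated beforehand by reflux in acetone so that the styryl and coumarin double bonds are not hydrogenated, then gives 23.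

**Step 12.**
- What may go wrong: γ-deprotonation at the C4 methyl group instead of C5 would lead to an exocyclic alkene, and the β,γ-enone may slip back into conjugation during protonation or isolation.
- Fallback, from 18 back to 20: enol acetylation with isopropenyl acetate and TsOH gives, under thermodynamic control, the endocyclic dienol acetate of 18, F4. NaBH4 (EtOH–THF, 0 °C) cleaves the acetate and reduces the kinetically formed β,γ-enone in situ to (5S,6R)-5-(7-methoxy-2-oxo-2H-chromen-6-yl)-6-[(E)-2-(7-methoxy-2-oxo-2H-chromen-6-yl)ethenyl]-3,6-dimethylcyclohex-3-en-1-ol F5. Buffered Dess–Martin oxidation returns to 20.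

**Step 9.**
- What may go wrong: the isopropyl or aryl Grignard reagent may add to the lactone carbonyl or to C4 of the coumarin before transmetalation is complete.
- Fallback, from 10 back to 16: direct insertion of zinc dust into 10 in the presence of LiCl (THF, 25–50 °C), which involves no magnesium reagent, gives iodo(7-methoxy-2-oxo-2H-chromen-6-yl)zinc F6. This is used in step 10 in place of 14 and rejoins the route at 16.

## Further compounds

F1 | step 10 | (2S,3R,5S)-2-(1-hydroxyethyl)-3-(7-methoxy-2-oxo-2H-chromen-6-yl)-2,5-dimethylcyclohexan-1-one (carbinol epimers) | CC(O)[C@@]1(C)C(=O)C[C@@H](C)C[C@@H]1c1cc2ccc(=O)oc2cc1OC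
F2 | step 10 | (2R,3R,5S)-2-ethenyl-3-(7-methoxy-2-oxo-2H-chromen-6-yl)-2,5-dimethylcyclohexan-1-one | C=C[C@@]1(C)C(=O)C[C@@H](C)C[C@@H]1c1cc2ccc(=O)oc2cc1OC
F3 | step 14 | 1,3-dithiolane of 20 (spiro at the former carbonyl carbon; stereocentres as in 20) | COc1cc2oc(=O)ccc2cc1/C=C/[C@@]1(C)C2(SCCS2)CC(C)=C[C@@H]1c1cc2ccc(=O)oc2cc1OC
F4 | step 12 | dienol acetate of 18 (1-acetoxycyclohexa-1,3-diene, double bonds C1=C2 and C3=C4 in the locants of 18) | COc1cc2oc(=O)ccc2cc1/C=C/[C@@]1(C)C(OC(C)=O)=CC(C)=C[C@@H]1c1cc2ccc(=O)oc2cc1OC
F5 | step 12 | (5S,6R)-5-(7-methoxy-2-oxo-2H-chromen-6-yl)-6-[(E)-2-(7-methoxy-2-oxo-2H-chromen-6-yl)ethenyl]-3,6-dimethylcyclohex-3-en-1-ol (carbinol epimers) | COc1cc2oc(=O)ccc2cc1/C=C/[C@@]1(C)C(O)CC(C)=C[C@@H]1c1cc2ccc(=O)oc2cc1OC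
F6 | step 9 | iodo(7-methoxy-2-oxo-2H-chromen-6-yl)zinc | COc1cc2oc(=O)ccc2cc1[Zn]I
A1 | alternative 1 | 6-[6-(tert-butyldiphenylsilyloxymethyl)-3,6-dimethylcyclohex-2-en-1-yl]-7-methoxycoumarin, single stereoisomer | CC(C)(C)[Si](OC[C@@]1(C)CCC(C)=C[C@@H]1c1cc2ccc(=O)oc2cc1OC)(c1ccccc1)c1ccccc1
A2 | alternative 1 | 6-[(5Z)-2-(tert-butyldiphenylsilyloxymethyl)-1-hydroxy-2,5-dimethyl-6-(trimethylsilyl)hex-5-en-1-yl]-7-methoxycoumarin (either carbinol epimer) | C[Si](C)(C)/C=C(/C)CC[C@](C)(CO[Si](c1ccccc1)(c1ccccc1)C(C)(C)C)C(O)c1cc2ccc(=O)oc2cc1OC
A3 | alternative 2 | pinacol boronate of 3-[2-methoxy-4-(triisopropylsilyloxy)phenyl]-4,7-dimethylocta-1,7-dien-4-yl, single stereoisomer | CC1(C)OB(OC1(C)C)[C@@](C)(CCC(C)=C)[C@H](C=C)c1ccc(O[Si](C(C)C)(C(C)C)C(C)C)cc1OC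
A4 | alternative 2 | 4,4,5,5-tetramethyl-2-[(2Z)-penta-2,4-dien-2-yl]-1,3,2-dioxaborolane | C=C/C=C(\C)B1OC(C)(C)C(C)(C)O1
A5 | alternative 2 | 2-methoxy-4-(triisopropylsilyloxy)phenyl trifluoromethanesulfonate | COc1cc(O[Si](C(C)C)(C(C)C)C(C)C)ccc1OS(=O)(=O)C(F)(F)F
A6 | alternative 2 | 3-methylbut-3-enyllithium | [Li]CCC(C)=C
A7 | alternative 3 | 2-(7-methoxy-2-oxochromen-6-yl)-1,4-dimethyl-3-(trimethylsilyl)cyclohex-4-ene-1-carbaldehyde (silyl-bearing centre as formed) | O=C[C@@]1(C)CC=C(C)C([Si](C)(C)C)[C@@H]1c1cc2ccc(=O)oc2cc1OC
A8 | alternative 3 | (2E)-3-(7-methoxy-2-oxo-2H-chromen-6-yl)-2-methylprop-2-enal | COc1cc2oc(=O)ccc2cc1/C=C(\C)C=O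
A9 | alternative 3 | (E)-trimethyl(2-methylbuta-1,3-dien-1-yl)silane | C[Si](C)(C)/C=C(\C)C=C
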